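**Plan**

1. Numbering: aristolane numbers for the sesquiterpene part (C1 benzylic CH, C8 and C9 the dione, C10 the ether carbon, C11 the cyclopropane CMe2); primed numbers for the phenol ring (C1′ acyl, C2′ OH, C4′ OMe, C5′ bonded to C1, C6′ bonded to O).
2. Cuts, from the target backwards: C8 carbonyl (back to a silyl-protected carbinol); C1′–acyl (Friedel–Crafts); O–C6′ (aryl C–H etherification directed by the C10 hydroxyl); C10–O and C1–C5′ (enol ether oxidation and aryl conjugate addition on a 1(10)-en-9-one); C9–O (dienolate hydroxylation of aristolone); C6–C11 and C7–C11 (isopropylidene transfer); C9=C10 and C5–C6 (Robinson annulation); C4–CH3 (asymmetric methyl addition).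
3. Enabling feature: the dihydrofuran oxygen joins the tertiary carbon C10 to C6′, and C6′ is ortho to C5′, which is bonded to the neighbouring carbon C1. With O–C6′ opened the molecule is a tertiary 2-arylethanol whose hydroxyl sits over its own ortho C–H.
4. Forward order: ring A is the starting cyclohexenone; then ring B (Robinson annulation), the cyclopropane, oxygen at C9, aryl at C1, hydroxyl at C10, the dihydrofuran ring, the cinnamoyl ketone, and the C8 ketone last.
5. Stereochemistry: C4 from a copper-catalysed enantioselective methyl addition; C5 from Michael addition anti to the C4 methyl; C6 and C7 from ylide attack anti to the C5 methyl; C1 and C10 from attack anti to the cyclopropane, which places aryl and hydroxyl cis; the alkene geometry comes with (E)-4-methoxycinnamic acid.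

Key step: step 11

Assumption: the C8 and C9 carbinol centres formed in step 6 are provisional (both carbons end as ketones); they are drawn as expected for attack anti to the cyclopropane, and the C8 centre is carried as drawn until step 15.

**Route**

Step 1
Reactants: 1 2-methylcyclohex-2-en-1-one
Product: 3 (R)-(2,3-dimethylcyclohex-1-en-1-yl)oxytrimethylsilane, via dimethylaluminium enolate 2 (not isolated)
Conditions: Me3Al, Cu(OTf)2 (2 mol%), BINOL-derived N,N-bis(1-phenylethyl)phosphoramidite (4 mol%, the enantiomer that gives the R adduct), Et2O, −30 °C; then TMSOTf, THF, −30 → 0 °C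
Reagents that add atoms: trimethylaluminium C[Al](C)C; trimethylsilyl trifluoromethanesulfonate C[Si](C)(C)OS(=O)(=O)C(F)(F)F
Why: Copper-catalysed asymmetric conjugate addition of Me3Al to an α-substituted cyclohexenone, in which the chiral phosphoramidite sets the methyl-bearing centre (C4 of the aristolane numbering) and O-silylation of the aluminium enolate keeps the enolate regiochemistry for the next step.

Step 2
Reactants: 3 (R)-(2,3-dimethylcyclohex-1-en-1-yl)oxytrimethylsilane; 4 but-3-en-2-one
Product: 5 (2S,3R)-2,3-dimethyl-2-(3-oxobutyl)cyclohexan-1-one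
Conditions: BF3·OEt2, iPrOH, CH2Cl2–MeNO2, −78 °C
Reagents that add atoms: none
Why: Mukaiyama–Michael addition in which the enone approaches C2 of the silyl enol ether anti to the pseudoaxial C3 methyl group (allylic 1,2-strain), so the quaternary centre (C5) forms with the two methyl groups cis.

Step 3
Reactants: 5 (2S,3R)-2,3-dimethyl-2-(3-oxobutyl)cyclohexan-1-one
Product: 6 (4aS,5R)-4a,5-dimethyl-4,4a,5,6,7,8-hexahydronaphthalen-2(3H)-one
Conditions: KOH, MeOH, 60 °C
Reagents that add atoms: none
Why: Intramolecular aldol condensation (second stage of the Robinson annulation) closes ring B as the 9-en-8-one; neither existing stereocentre is enolisable.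

Step 4
Reactants: 6 (4aS,5R)-4a,5-dimethyl-4,4a,5,6,7,8-hexahydronaphthalen-2(3H)-one
Product: 7 4a,5-dimethyl-5,6,7,8-tetrahydronaphthalen-2(4aH)-one (cross-conjugated 6,9-dien-8-one, methyl groups cis as in 6)
Conditions: DDQ, dioxane, reflux
Reagents that add atoms: none
Why: DDQ dehydrogenation of a bicyclic enone at its α′,β′ positions under neutral conditions, the reaction that turns steroidal 4-en-3-ones into 1,4-dien-3-ones.

Step 5
Reactants: 7 4a,5-dimethyl-5,6,7,8-tetrahydronaphthalen-2(4aH)-one
Product: 8 aristolone, (1aR,7R,7aR,7bS)-1,1,7,7a-tetramethyl-1a,4,5,6,7,7b-hexahydro-1H-cyclopropa[a]naphthalen-2-one (aristol-9-en-8-one)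
Conditions: iPrPh2S+ BF4−, LiN(iPr)2, DME, −78 °C; then 7, −78 → −20 °C
Reagents that add atoms: isopropyldiphenylsulfonium tetrafluoroborate CC(C)[S+](c1ccccc1)c1ccccc1.F[B-](F)(F)F
Why: Corey–Chaykovsky-type isopropylidene transfer in which the sulfonium ylide adds to C6 of the less substituted enone double bond anti to the angular C5 methyl and closes onto C7, setting C6 and C7 with the cyclopropane anti to that methyl.

Step 6
Reactants: 8 aristolone
Product: 11 aristol-1(10)-ene-8,9-diol (8-OH on the cyclopropane face; 9-OH on the methyl face), via potassium dienolate 9 (not isolated), via 9-hydroxyaristol-1(10)-en-8-one 10 (not isolated)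
Conditions: KN(SiMe3)2, THF, −78 °C; 2-(phenylsulfonyl)-3-phenyloxaziridine, −78 °C; then MeOH, NaBH4 (excess), −78 → 0 °C
Reagents that add atoms: 2-(phenylsulfonyl)-3-phenyloxaziridine O=S(=O)(N1OC1c1ccccc1)c1ccccc1
Why: Oxaziridine hydroxylation of an extended enolate: C1 is deprotonated because the only α′ hydrogen is on the cyclopropane, oxygen enters at the α-carbon C9 with the double bond moving to C1=C10, and borohydride then reduces the isomerisation-prone ketol in the same flask from the face anti to the cyclopropane.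

Step 7
Reactants: 11 aristol-1(10)-ene-8,9-diol
Product: 12 8-hydroxyaristol-1(10)-en-9-one (8-OH on the cyclopropane face)
Conditions: MnO2, CH2Cl2, rt
Reagents that add atoms: none
Why: MnO2 oxidises only the allylic C9 carbinol to the conjugated enone; the C8 carbinol next to the cyclopropane is not allylic and should remain.

Step 8
Reactants: 12 8-hydroxyaristol-1(10)-en-9-one
Product: 13 8-(triisopropylsilyloxy)aristol-1(10)-en-9-one
Conditions: TIPSOTf, 2,6-lutidine, CH2Cl2, 0 °C
Reagents that add atoms: triisopropylsilyl trifluoromethanesulfonate CC(C)[Si](OS(=O)(=O)C(F)(F)F)(C(C)C)C(C)C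
Why: Silylation of a secondary alcohol with a silyl triflate; the bulky ether is chosen to survive the organometallic, oxidative and Lewis-acid steps that follow.

Step 9
Reactants: 13 8-(triisopropylsilyloxy)aristol-1(10)-en-9-one; 14 1-bromo-2,4-dimethoxybenzene
Product: 16 1-(2,4-dimethoxyphenyl)-8-(triisopropylsilyloxy)-9-(trimethylsilyloxy)aristol-9-ene (aryl on the methyl face), via (2,4-dimethoxyphenyl)magnesium bromide 15 (not isolated)
Conditions: 14, Mg, THF, rt; then 13, CuBr·SMe2 (20 mol%), TMSCl, THF, −78 → −40 °C; Et3N, NaHCO3 work-up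
Reagents that add atoms: chlorotrimethylsilane C[Si](C)(C)Cl
Why: Copper-catalysed, TMSCl-accelerated conjugate addition of an aryl Grignard reagent with silyl trapping of the enolate; the aryl group should enter C1 axially on the ring-A half-chair from the face anti to the cyclopropane, whose endo methyl overhangs the C9–C10–C1 π-face, which sets C1.

Step 10
Reactants: 16 1-(2,4-dimethoxyphenyl)-8-(triisopropylsilyloxy)-9-(trimethylsilyloxy)aristol-9-ene
Product: 18 1-(2,4-dimethoxyphenyl)-10-hydroxy-8-(triisopropylsilyloxy)aristolan-9-one (aryl and hydroxyl cis; both on the methyl face), via 10-trimethylsilyloxy ketone 17 (not isolated)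
Conditions: DMDO, acetone–CH2Cl2, −78 → −20 °C; then citric acid, MeOH, 0 °C
Reagents that add atoms: dimethyldioxirane CC1(C)OO1
Why: Rubottom oxidation in which the small oxidant reaches the tetrasubstituted silyl enol ether only from the face anti to the gem-dimethylcyclopropane (the bias known from additions to car-3-ene), silyl shift gives the α-silyloxy ketone and mild acid removes the trimethylsilyl group alone, setting C10 with the hydroxyl cis to the aryl group.

Step 11
Reactants: 18 1-(2,4-dimethoxyphenyl)-10-hydroxy-8-(triisopropylsilyloxy)aristolan-9-one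
Product: 19 dihydrobenzofuran-fused 8-(triisopropylsilyloxy)aristolan-9-one (O links C10 to C6′; C1–C5′; 2′,4′-dimethoxy; cis ring fusion)
Conditions: Pd(OAc)2 (10 mol%), PhI(OAc)2, Li2CO3, C6F6, 100 °C
Reagents that add atoms: none
Why: Divalent palladium binds the C10 alkoxide and, assisted by acetate, palladates C6′–H to give a six-membered oxapalladacycle; PhI(OAc)2 oxidises this to tetravalent palladium and C–O reductive elimination releases the ether. The closest known reaction type is the hydroxyl-directed C–H activation and C–O cyclisation of tertiary 2-arylethanols to dihydrobenzofurans with the same reagents. The five-membered dihydrofuran ring closes by reductive elimination from the six-membered palladacycle, not by attack of oxygen on the arene. No stereocentre is formed; the cis fusion is inherited from the cis aryl and hydroxyl groups set in steps 9 and 10. The step needs site selectivity, which is secured because C6′ is the only ortho C–H (the other ortho carbon, C4′, carries methoxy) and the hydroxyl holds palladium next to it. It also needs chemoselectivity, secured because the tertiary alcohol has no carbinol hydrogen to be oxidised, the C8 alcohol is silylated and Li2CO3 buffers the acetic acid formed.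

Step 12
Reactants: 20 (E)-4-methoxycinnamic acid
Product: 21 (E)-4-methoxycinnamoyl chloride
Conditions: (COCl)2, DMF (cat.), CH2Cl2, 0 °C → rt; concentrated and used directly
Reagents that add atoms: oxalyl chloride ClC(=O)C(Cl)=O
Why: Standard acid chloride formation through the chloroiminium species from DMF and oxalyl chloride, which leaves the E alkene untouched.

Step 13
Reactants: 19 dihydrobenzofuran-fused 8-(triisopropylsilyloxy)aristolan-9-one; 21 (E)-4-methoxycinnamoyl chloride
Product: 23 1′-[(E)-4-methoxycinnamoyl]-2′-hydroxy-4′-methoxy dihydrobenzofuran-fused 8-(triisopropylsilyloxy)aristolan-9-one, via 2′-methyl ether 22 (not isolated)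
Conditions: AlCl3, CH2Cl2, 0 °C → rt; aqueous HCl work-up
Reagents that add atoms: none
Why: Friedel–Crafts acylation at C1′, the position para to the C4′ methoxy group and flanked by the ring oxygen (C3′ lies between two methoxy groups, the C4′ methyl being turned toward it by the C1 substituent), followed by AlCl3-chelation-assisted cleavage of the methyl ether ortho to the new ketone; the other ortho oxygen is bonded to the tertiary, α-keto carbon C10 and cannot be cleaved by substitution.

Step 14
Reactants: 23 1′-[(E)-4-methoxycinnamoyl]-2′-hydroxy-4′-methoxy dihydrobenzofuran-fused 8-(triisopropylsilyloxy)aristolan-9-one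
Product: 24 8-hydroxy-9-ketone (1′-[(E)-4-methoxycinnamoyl]-2′-hydroxy-4′-methoxy dihydrobenzofuran-fused 8-hydroxyaristolan-9-one)
Conditions: HF·pyridine, THF, 0 °C → rt
Reagents that add atoms: none
Why: Fluoride cleavage of the silyl ether under mildly acidic conditions, which avoids base-induced closure of the 2′-hydroxychalcone to a flavanone.

Step 15
Reactants: 24 8-hydroxy-9-ketone
Product: 25 CNP0121765.1
Conditions: DMP, CH2Cl2, 0 °C → rt
Reagents that add atoms: none
Why: DMP oxidation of the secondary α-ketol to the 1,2-diketone; neither carbonyl can enolise (C7 is a cyclopropane carbon, C10 is quaternary), so no stereocentre is at risk, and the hydrogen-bonded phenol is not expected to react.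

**Compound list**

1 | 2-methylcyclohex-2-en-1-one | CC1=CCCCC1=O | starting material
2 | dimethylaluminium (R)-2,3-dimethylcyclohex-1-en-1-olate | C[C@@H]1CCCC(O[Al](C)C)=C1C | intermediate
3 | (R)-(2,3-dimethylcyclohex-1-en-1-yl)oxytrimethylsilane | C[C@@H]1CCCC(O[Si](C)(C)C)=C1C | intermediate
4 | but-3-en-2-one | CC(=O)C=C | starting material
5 | (2S,3R)-2,3-dimethyl-2-(3-oxobutyl)cyclohexan-1-one | CC(=O)CC[C@@]1(C)[C@H](C)CCCC1=O | intermediate
6 | (4aS,5R)-4a,5-dimethyl-4,4a,5,6,7,8-hexahydronaphthalen-2(3H)-one | O=C1C=C2CCC[C@@H](C)[C@]2(C)CC1 | intermediate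
7 | 4a,5-dimethyl-5,6,7,8-tetrahydronaphthalen-2(4aH)-one (cis-dimethyl cross-conjugated dienone) | O=C1C=C2CCC[C@@H](C)[C@]2(C)C=C1 | intermediate
8 | aristolone (aristol-9-en-8-one; cyclopropane anti to the C5 methyl) | O=C1C=C2CCC[C@@H](C)[C@]2(C)[C@H]3[C@@H]1C3(C)C | intermediate
9 | potassium dienolate of aristolone (C8–O−; C8=C9; C10=C1) | [K+].[O-]C1=CC2=CCC[C@@H](C)[C@]2(C)[C@H]3[C@@H]1C3(C)C | intermediate
10 | 9-hydroxyaristol-1(10)-en-8-one (9-OH on the methyl face) | O=C1[C@@H](O)C2=CCC[C@@H](C)[C@]2(C)[C@H]3[C@@H]1C3(C)C | intermediate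
11 | aristol-1(10)-ene-8,9-diol (8-OH on the cyclopropane face; 9-OH on the methyl face) | O[C@@H]1[C@@H](O)C2=CCC[C@@H](C)[C@]2(C)[C@H]3[C@@H]1C3(C)C | intermediate
12 | 8-hydroxyaristol-1(10)-en-9-one | O[C@@H]1C(=O)C2=CCC[C@@H](C)[C@]2(C)[C@H]3[C@@H]1C3(C)C | intermediate
13 | 8-(triisopropylsilyloxy)aristol-1(10)-en-9-one | CC(C)[Si](C(C)C)(C(C)C)O[C@@H]1C(=O)C2=CCC[C@@H](C)[C@]2(C)[C@H]3[C@@H]1C3(C)C | intermediate
14 | 1-bromo-2,4-dimethoxybenzene | COc1ccc(Br)c(OC)c1 | starting material
15 | (2,4-dimethoxyphenyl)magnesium bromide | COc1ccc([Mg]Br)c(OC)c1 | intermediate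
16 | 1-(2,4-dimethoxyphenyl)-8-(triisopropylsilyloxy)-9-(trimethylsilyloxy)aristol-9-ene | CC(C)[Si](C(C)C)(C(C)C)O[C@@H]1C(O[Si](C)(C)C)=C2[C@@H](c4ccc(OC)cc4OC)CC[C@@H](C)[C@]2(C)[C@H]3[C@@H]1C3(C)C | intermediate
17 | 1-(2,4-dimethoxyphenyl)-8-(triisopropylsilyloxy)-10-(trimethylsilyloxy)aristolan-9-one | CC(C)[Si](C(C)C)(C(C)C)O[C@@H]1C(=O)[C@]2(O[Si](C)(C)C)[C@@H](c4ccc(OC)cc4OC)CC[C@@H](C)[C@]2(C)[C@H]3[C@@H]1C3(C)C | intermediate
18 | 1-(2,4-dimethoxyphenyl)-10-hydroxy-8-(triisopropylsilyloxy)aristolan-9-one (aryl and hydroxyl cis) | CC(C)[Si](C(C)C)(C(C)C)O[C@@H]1C(=O)[C@]2(O)[C@@H](c4ccc(OC)cc4OC)CC[C@@H](C)[C@]2(C)[C@H]3[C@@H]1C3(C)C | intermediate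
19 | dihydrobenzofuran-fused 8-(triisopropylsilyloxy)aristolan-9-one (O links C10 and C6′; 2′,4′-dimethoxy) | CC(C)[Si](C(C)C)(C(C)C)O[C@@H]1C(=O)[C@@]24Oc5cc(OC)cc(OC)c5[C@H]4CC[C@@H](C)[C@]2(C)[C@H]3[C@@H]1C3(C)C | intermediate
20 | (E)-4-methoxycinnamic acid | COc1ccc(/C=C/C(O)=O)cc1 | starting material
21 | (E)-4-methoxycinnamoyl chloride | COc1ccc(/C=C/C(Cl)=O)cc1 | intermediate
22 | 1′-[(E)-4-methoxycinnamoyl]-2′,4′-dimethoxy derivative of 19 | CC(C)[Si](C(C)C)(C(C)C)O[C@@H]1C(=O)[C@@]24Oc5c(C(=O)/C=C/c6ccc(OC)cc6)c(OC)cc(OC)c5[C@H]4CC[C@@H](C)[C@]2(C)[C@H]3[C@@H]1C3(C)C | intermediate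
23 | 1′-[(E)-4-methoxycinnamoyl]-2′-hydroxy-4′-methoxy derivative of 19 | CC(C)[Si](C(C)C)(C(C)C)O[C@@H]1C(=O)[C@@]24Oc5c(C(=O)/C=C/c6ccc(OC)cc6)c(O)cc(OC)c5[C@H]4CC[C@@H](C)[C@]2(C)[C@H]3[C@@H]1C3(C)C | intermediate
24 | 8-hydroxy-9-ketone (desilylated 23) | O[C@@H]1C(=O)[C@@]24Oc5c(C(=O)/C=C/c6ccc(OC)cc6)c(O)cc(OC)c5[C@H]4CC[C@@H](C)[C@]2(C)[C@H]3[C@@H]1C3(C)C | intermediate
25 | CNP0121765.1 | COc1ccc(/C=C/C(=O)c2c(O)cc(OC)c3c2O[C@]24C(=O)C(=O)[C@@H]5[C@@H](C5(C)C)[C@@]2(C)[C@H](C)CC[C@H]34)cc1 | target

**Count and risks**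

Total step count: 15. Longest linear sequence: 14 steps (steps 1–11 and 13–15); step 12 is a one-step side branch.

Steps most likely to fail:

Step 9. Facial selectivity of the aryl transfer may be poor: delivery to C1 on the cyclopropane face, away from the axial C5 methyl, competes with the wanted axial delivery anti to the cyclopropane. Step 10 would then place the hydroxyl trans to the aryl group and the ring could not close. The fallback replaces substrate control by a stereospecific sequence and also bypasses step 10. It sets out from 16 in whichever C1 configuration it is obtained, since C1 becomes trigonal. DDQ with 2,6-lutidine in MeCN oxidises the silyl enol ether to the β-aryl enone 1-(2,4-dimethoxyphenyl)-8-(triisopropylsilyloxy)aristol-1(10)-en-9-one F1. DMDO then epoxidises the C1=C10 bond on the face anti to the cyclopropane to give 1,10-epoxy-1-(2,4-dimethoxyphenyl)-8-(triisopropylsilyloxy)aristolan-9-one F2. Hydrogenolysis of the benzylic C1–O bond (H2, Pd/C, EtOAc), which on palladium should go with inversion, puts hydrogen on the cyclopropane face of C1 and leaves the C10 hydroxyl cis to the aryl group. The detour returns to the route at 18.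

Step 11. Oxidative degradation may outrun cyclopalladation: cleavage of the C9–C10 bond or acyl shift of the α-ketol under PhI(OAc)2 at 100 °C, or acetoxylation of the electron-rich ring. The fallback forms the same O–C6′ bond by cross-coupling to a halide placed at C6′, and sets out from 13. Iodination of commercial 1-bromo-3,5-dimethoxybenzene with N-iodosuccinimide gives 1-bromo-2-iodo-3,5-dimethoxybenzene F3. Iodine–magnesium exchange (iPrMgCl·LiCl, THF, −40 °C) gives (2-bromo-4,6-dimethoxyphenyl)magnesium chloride F4. Addition to 13 under the conditions of step 9 gives 1-(2-bromo-4,6-dimethoxyphenyl)-8-(triisopropylsilyloxy)-9-(trimethylsilyloxy)aristol-9-ene F5. Oxidation as in step 10 gives, through 1-(2-bromo-4,6-dimethoxyphenyl)-8-(triisopropylsilyloxy)-10-(trimethylsilyloxy)aristolan-9-one F6, the bromo ketol 1-(2-bromo-4,6-dimethoxyphenyl)-10-hydroxy-8-(triisopropylsilyloxy)aristolan-9-one F7. Palladium-catalysed intramolecular C–O coupling (Pd(OAc)2, 2-(di-tert-butylphosphino)-1,1′-binaphthyl, Cs2CO3, toluene, 80 °C) then joins the C10 oxygen to C6′ without an oxidant. The detour returns to the route at 19.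

Step 13. The Lewis acid may open the gem-dimethylcyclopropane (HCl with AlCl3), remove the silyl ether early or cleave further methyl ethers. The fallback separates acylation from ether cleavage and uses no strong Lewis acid; it sets out from 19. Acid 20 is activated as its mixed anhydride with trifluoroacetic anhydride (CH2Cl2, 0 °C → rt) and acylates C1′ to give the 2′-methyl ether 22, now isolated. MgI2·OEt2 (toluene, 60 °C) then cleaves only the methoxy group chelated to the new ketone. The detour returns to the route at 23 and makes no compound outside the list (F0).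

**Further compounds**

F1 | step 9 | 1-(2,4-dimethoxyphenyl)-8-(triisopropylsilyloxy)aristol-1(10)-en-9-one | CC(C)[Si](C(C)C)(C(C)C)O[C@@H]1C(=O)C2=C(c4ccc(OC)cc4OC)CC[C@@H](C)[C@]2(C)[C@H]3[C@@H]1C3(C)C
F2 | step 9 | 1,10-epoxy-1-(2,4-dimethoxyphenyl)-8-(triisopropylsilyloxy)aristolan-9-one (epoxide oxygen anti to the cyclopropane) | CC(C)[Si](C(C)C)(C(C)C)O[C@@H]1C(=O)[C@@]26O[C@@]6(c4ccc(OC)cc4OC)CC[C@@H](C)[C@]2(C)[C@H]3[C@@H]1C3(C)C
F3 | step 11 | 1-bromo-2-iodo-3,5-dimethoxybenzene | Brc1cc(OC)cc(OC)c1I
F4 | step 11 | (2-bromo-4,6-dimethoxyphenyl)magnesium chloride | COc1cc(Br)c([Mg]Cl)c(OC)c1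
F5 | step 11 | 1-(2-bromo-4,6-dimethoxyphenyl)-8-(triisopropylsilyloxy)-9-(trimethylsilyloxy)aristol-9-ene | CC(C)[Si](C(C)C)(C(C)C)O[C@@H]1C(O[Si](C)(C)C)=C2[C@@H](c4c(Br)cc(OC)cc4OC)CC[C@@H](C)[C@]2(C)[C@H]3[C@@H]1C3(C)C
F6 | step 11 | 1-(2-bromo-4,6-dimethoxyphenyl)-8-(triisopropylsilyloxy)-10-(trimethylsilyloxy)aristolan-9-one | CC(C)[Si](C(C)C)(C(C)C)O[C@@H]1C(=O)[C@]2(O[Si](C)(C)C)[C@@H](c4c(Br)cc(OC)cc4OC)CC[C@@H](C)[C@]2(C)[C@H]3[C@@H]1C3(C)C
F7 | step 11 | 1-(2-bromo-4,6-dimethoxyphenyl)-10-hydroxy-8-(triisopropylsilyloxy)aristolan-9-one | CC(C)[Si](C(C)C)(C(C)C)O[C@@H]1C(=O)[C@]2(O)[C@@H](c4c(Br)cc(OC)cc4OC)CC[C@@H](C)[C@]2(C)[C@H]3[C@@H]1C3(C)C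
F0 | step 13 | none | none
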